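**The unit.** A unit of starting material consumed took a unit of reagent with it: in the north-west run, target plus side product read 74.0% of the charge at 120 min, and the reagent charged was 74.0% of the starting material.

all flasks: starting material 0.050 M

| charge | reagent | remark | time |
|---|---|---|---|
| north-west | 0.037 M | run made earlier |  |
| west | 0.15 M | run made earlier |  |
| flask | 0.0750 M |  | 2.5 h |

| run | time / min | target / % | side product / % | starting material / % |
|---|---|---|---|---|
| north-west | 15.0 | 52 | 11 | 31 |
| north-west | 40.0 | 57 | 14 | 27 |
| north-west | 80.0 | 59 | 16 | 24 |
| north-west | 120 | 59 | 15 | 28 |
| west | 15.0 | 81 | 17 | 2 |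
| west | 40.0 | 81 | 21 | 0 |
| west | 80.0 | 78 | 19 | 0 |
| west | 120 | 80 | 20 | 0 |

(each reading ± 1.5 percentage points)

- the analysis behind the earlier runs scatters by 1.5 percentage points, standard deviation

- ratio of target to side product at 1.5 s
- ratio of target to side product at 2.0 min
- ratio of target to side product at 2.5 h
- which of target and side product there is more of at 2.5 h

**The correction.** I treated side product as the small correction and target as the remainder. The last west reading gave 0.200 for the side share, the fraction of each consumed unit found as side product at the end. The north-west run read 0.203.

**First rung.** West starting material fell to 2% by 15.0 min. With reagent in excess, that reading gave a pseudo-first-order time of 3.83 min, a rough figure given the scatter of 1.5 percentage points.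

**Second rung.** Side product may have trailed: at 15.0 min the west run read 17% against a last 20%, and the ratio of target to side product read 4.76. I expected the flask's early ratios above the late one, but I put no number on them, as no reading came earlier.

**Last rung.** The flask's reagent excess was 50.0% of the starting material, a quarter of the west excess, so I stretched the time to 15.3 min. The flask's 2.5 h was ten times that, so I reckoned on full consumption, side product at 20.0% of the charge and a ratio of 4.00.

**The forecast.** It gave 4.8 at 1.5 s (range 3.6 to 20), 4.6 at 2.0 min (range 3.6 to 9) and 4 at 2.5 h (range 3.7 to 4.3), with target ahead. Unlike me, it put numbers on the early ratios: “Early values are probably somewhat higher but are poorly constrained, since no run samples that early.”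

**The flask.** The ratio came out at 259 at 1.5 s, 6.40 at 2.0 min and 3.96 at 2.5 h, with target ahead.

    starting material + reagent ⇌ intermediate A (K = 1.50 M⁻¹, k = 0.0830 M⁻¹ s⁻¹)
    starting material + reagent ⇌ intermediate B (K = 4.20 M⁻¹, k = 0.110 M⁻¹ s⁻¹)
    intermediate C → side product (k = 0.00840 s⁻¹)
    starting material + reagent → target (k = 0.100 M⁻¹ s⁻¹)
    intermediate B → intermediate C (k = 0.00310 s⁻¹)
    intermediate B → side product (k = 0.00470 s⁻¹)

Side product in the flask stood at 12.3% after 0.0750 h and 19.2% after 0.250 h, then reached 20.2% at the end, which the side share had put at 20.0%. In the neighbour charged with 0.019 M of reagent, the limiting reagent fell to 0%, so 38.0% of the starting material was consumed. The side share turned that into 7.60% side product, and the neighbour held 7.66%.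

The runs are simulated with made-up constants, and the scatter is random.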